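I had no constants for these flasks, so I set out to read one from the earlier runs.

the same everywhere: second catalyst 5.4 mM

|  | starting material | partner | free catalyst | remark | time |
|---|---|---|---|---|---|
| alpha | 0.10 M | 0.15 M | 2.5 mM | run made earlier |  |
| eta | 0.10 M | 0.15 M | 1.2 mM | run made earlier |  |
| autumn | 0.10 M (fed, over 20.0 h) | 0.150 M | 2.5 mM | all but starting material at the start; starting material goes in evenly over 20.0 h, the run ends at 20 h | 20 h |
| spring | 0.10 M | 0.150 M | 2.5 mM | everything together in a closed stirred flask, run for 20 h | 20 h |
| noon | 0.10 M | 0.150 M | 2.5 mM | a tube with plug flow, the mixed feed as stated, residence time 20 h | 20 h |
| dusk | 0.10 M | 0.150 M | 2.5 mM | one stirred flow tank at steady state, fed with the mixture as stated, mean residence time 20 h |  |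

alpha run (percent of the starting material charged)

| time / h | target / % | over-reaction product / % |
|---|---|---|
| 2.50 | 2.4 | 0 |
| 8.00 | 15.0 | 1.2 |
| 12.0 | 24.8 | 2.1 |
| 20.0 | 37.4 | 7.5 |

eta run (percent of the starting material charged)

| time / min | target / % | over-reaction product / % |
|---|---|---|
| 10.0 | 0.4 | 0.6 |
| 20.0 | 1.0 | 0 |
| 50.0 | 0.9 | 0 |
| 120 | 0.8 | 0.2 |

(readings scatter by 0.5 percentage points)

* the set-up with the highest share of target in all that became target or over-reaction product, at the outlet or at the end ("none" if the first two lie within 2 percentage points) (autumn / spring / noon / dusk / none)
* share of target in all that became target or over-reaction product, at the outlet or at the end, autumn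
* share of target in all that became target or over-reaction product, at the outlet or at the end, spring
* share of target in all that became target or over-reaction product, at the outlet or at the end, noon
* share of target in all that became target or over-reaction product, at the outlet or at the end, dusk

- the stated concentrations are those of everything mixed, before any reaction; amounts are the same in each set-up
- the analysis behind the earlier runs scatters by 0.5 percentage points, standard deviation
- steps under discussion: starting material + free catalyst -> free catalyst + intermediate; partner + second catalyst + intermediate -> second catalyst + target; partner + target -> over-reaction product
- the feed brings no volume worth counting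
- the earlier runs were made in a closed, stirred flask

The last step consumes target with partner, and partner was charged at 1.50 of the starting-material charge. So I treated the step as pseudo-first-order in target, with partner's fall averaged in. In fractions of the charge, the alpha run gave by trapezoids:

area under target = 3.79 h

loss rate per target = over-reaction product / area = 0.0198 h⁻¹

Mean age of target is area over target, so:

share = 1 / (1 + loss rate × mean age)

I took two extremes. With target born at the end, age is zero and the share is 100 %. With target aged the full 20 h, the share is 71.7 %. I put the dusk tank on this second extreme: its mean residence time is the mean age of what leaves.

Spring and noon repeat the alpha history. The alpha age was 10.1 h, about half of the run, which gives 83.3 %.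

Autumn's feed adds a delay. Early target grows as the cube of time instead of the square, so I scaled the age by 3/4:

age = 7.61 h, share = 86.9 %

The forecast named autumn, with 87.5 % for autumn, 83.8 % for spring, 83.8 % for noon and 74 % for dusk: “Autumn is best, though at lower conversion.” My dusk figure stood lower than its 74 %.

The simulation gave autumn: autumn 88.2 %, spring 84.8 %, noon 84.8 %, dusk 74.8 %.

    starting material + free catalyst → free catalyst + intermediate (k = 58.1 M⁻¹ h⁻¹)
    partner + second catalyst + intermediate → second catalyst + target (k = 73.4 M⁻² h⁻¹)
    partner + target → over-reaction product (k = 0.157 M⁻¹ h⁻¹)

Turned back through the read loss rate, these shares give a mean target age of 6.76 h in autumn and 9.05 h in spring. The dusk share of 74.8 % stood above my 71.7 %. Autumn led spring by 3.4 percentage points, against a margin of 2 points. In spring, with the other concentrations as charged, the half-life of intermediate by its step was 12 h, shorter than the 29 h of target by over-reaction.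

(Readings and results were computed from invented constants.)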